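**Plan**

1. Tetralin numbering is used for every intermediate: C1 bears the aryl group, C2 the CH2OSO3H carbon (C2a), C3 the CH2OH carbon (C3a), C4 is the benzylic CH2, ring B is C1–C4/C4a/C8a and ring A is C4a–C8a.
2. Enabling feature: ring A has its hydroxyl on C7, para to C4a, with the methoxy group beside it on C6. This is what remains when a 2-alkyl-4-methoxyfuran (C4a, C5, C6, C7) adds an alkyne (C8a, C8) and the oxygen bridge of the adduct opens at C4a.
3. Retrosynthesis: cut C4a–C8a and C7–C8 (rings A and B together), then C3–C4 (aldol condensation with 4-methoxyfurfural), C2–C3 (enolate alkylation with a bromoacetate) and C1–C(alkyne) (conjugate alkynylation of an arylidene Meldrum's acid).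
4. Forward: the chain grows from C1 to C4 (alkynylated acid, auxiliary alkylation, lactone, furan attached five steps before it is consumed); one thermal step then closes ring B and ring A. Opening the lactone makes C2a an alcohol and C3a an amide, which later directs the sulfate to C2a.
5. Stereochemistry: C1 from the chiral rhodium catalyst, C2 from the oxazolidinone auxiliary, C3 from equilibration to the trans-lactone; the key step creates no stereocentre.
6. The alkyne is left unactivated, since no activating group on C8 could be removed cleanly; the cycloaddition relies on the electron-rich furan and the fully substituted tether.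

Key step: step 13

Assumption (step 3): the (R)-bisphosphine is taken to give the S configuration at C1 in the alkynylation product; if the sense of induction is opposite, the (S)-ligand is used.
Assumption (steps 17 and 18): sulfate monoesters are handled as their sodium salts and are drawn and named as the free hydrogen sulfates.

Step 1
Reactants: 1 4-bromofuran-2-carbaldehyde
Product: 4 4-methoxyfuran-2-carbaldehyde, via bromo acetal 2 (not isolated), via methoxy acetal 3 (not isolated)
Conditions: HC(OMe)3, MeOH, p-TsOH (cat.), rt; then NaOMe, CuBr (10 mol %), MeOH–NMP, 100 °C; then aq. citric acid, THF, rt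
Reagents that add atoms: sodium methoxide, [Na+].[O-]C; water, O
Why: One-pot acetalisation, copper-catalysed Ullmann-type methoxylation of the 3-bromofuran-type C–Br bond and mild acetal hydrolysis, in which the acetal keeps methoxide off the aldehyde and the released formyl group tempers the ring enol ether against the acid.

Step 2
Reactants: 5 4-(benzyloxy)-3-methoxybenzaldehyde; 6 Meldrum's acid
Product: 7 5-[4-(benzyloxy)-3-methoxybenzylidene]-2,2-dimethyl-1,3-dioxane-4,6-dione
Conditions: piperidine (cat.), AcOH (cat.), EtOH, rt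
Reagents that add atoms: none
Why: Knoevenagel condensation of a non-enolisable aldehyde with the strongly acidic cyclic malonate should give the doubly activated alkene needed for conjugate alkynylation.

Step 3
Reactants: 7 arylidene Meldrum's acid; 8 ethynyltrimethylsilane
Product: 9 (S)-alkynylated Meldrum's acid adduct
Conditions: [Rh(OAc)(C2H4)2]2 (2.5 mol %), (R)-DTBM-SEGPHOS (5.5 mol %), slow addition of 8, 1,4-dioxane, rt
Reagents that add atoms: none
Why: Rhodium-catalysed asymmetric conjugate alkynylation of an arylidene Meldrum's acid, in which an alkynyl–rhodium species adds to the exocyclic alkene and the chiral bisphosphine selects the face, so that C1 is set by catalyst control.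

Step 4
Reactants: 9 alkynylated Meldrum's acid adduct
Product: 10 (3S)-3-[4-(benzyloxy)-3-methoxyphenyl]-5-(trimethylsilyl)pent-4-ynoic acid
Conditions: DMF–H2O (10:1), 100 °C
Reagents that add atoms: water, O
Why: Hydrolytic opening of the acylal and thermal decarboxylation of the resulting malonic acid (Meldrum's acid cleavage) should leave the mono-acid, with the non-enolisable C1 centre untouched.

Step 5
Reactants: 10 alkynyl acid; 11 (4S)-4-benzyl-1,3-oxazolidin-2-one
Product: 13 N-acyl oxazolidinone, via mixed pivalic anhydride 12 (not isolated)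
Conditions: PivCl, Et3N, THF, −20 °C; then LiCl, 11, −20 °C → rt
Reagents that add atoms: none
Why: N-Acylation of the oxazolidinone through the mixed pivalic anhydride, which is attacked at its less hindered carbonyl, attaches the auxiliary without touching C1.

Step 6
Reactants: 13 N-acyl oxazolidinone; 14 tert-butyl bromoacetate
Product: 15 alkylated imide (C2 S, C1 S)
Conditions: NaN(SiMe3)2, THF, −78 °C; then 14, −78 → −40 °C
Reagents that add atoms: none
Why: Evans alkylation, in which the chelated Z-sodium enolate is attacked by the bromoacetate on the face away from the benzyl group of the (S)-auxiliary, sets C2 by auxiliary control irrespective of the neighbouring C1 centre.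

Step 7
Reactants: 15 alkylated imide
Product: 17 (4S)-4-[(1S)-1-(4-benzyloxy-3-methoxyphenyl)-3-(trimethylsilyl)prop-2-ynyl]oxolan-2-one, via hydroxy tert-butyl ester 16 (not isolated)
Conditions: LiBH4, MeOH (1 equiv), THF, 0 °C; then CF3CO2H, CH2Cl2, 0 °C → rt
Reagents that add atoms: none
Why: LiBH4 should reduce the activated imide carbonyl in the presence of the tert-butyl ester and release the auxiliary, and acid then cleaves the tert-butyl ester and closes the five-membered ring (reductive auxiliary removal, lactonisation) without affecting C1 or C2.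

Step 8
Reactants: 17 lactone; 4 4-methoxyfuran-2-carbaldehyde
Product: 19 (E)-furylmethylidene lactone, via aldol acetate 18 (not isolated)
Conditions: LiN(iPr)2, THF, −78 °C; then 4; then Ac2O, −78 °C → rt; then DBU, rt
Reagents that add atoms: none
Why: Aldol condensation: the lactone lithium enolate adds to the aldehyde anti to the C2 substituent, and acetylation followed by E1cB elimination should give the conjugated E-alkylidene lactone, in which C3 is trigonal so that no selectivity is required.

Step 9
Reactants: 19 furylmethylidene lactone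
Product: 20 saturated lactone as a mixture of C3 epimers
Conditions: Cu(OAc)2·H2O (5 mol %), 1,2-bis(diphenylphosphino)benzene (5 mol %), (EtO)2MeSiH, t-BuOH, toluene, rt
Reagents that add atoms: none
Why: Copper hydride-catalysed conjugate reduction delivers hydride to C4 of the unsaturated lactone and should leave the silylalkyne, the furan and the benzyl ether alone, while protonation of the enolate forms C3 without reliable control (the cis isomer is expected to predominate).

Step 10
Reactants: 20 saturated lactone (C3 mixture)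
Product: 21 (3R,4R)-trans lactone with terminal alkyne
Conditions: NaOMe (0.5 equiv), MeOH–THF, rt; AcOH quench
Reagents that add atoms: none
Why: Methoxide cleaves the alkynyl C–Si bond (protodesilylation) and equilibrates C3 through the lactone enolate to the more stable 2,3-trans lactone, so that C3 is set by thermodynamic control while the much less acidic C1–H is expected to stay untouched.

Step 11
Reactants: 21 trans lactone
Product: 22 γ-hydroxy Weinreb amide
Conditions: MeNH(OMe)·HCl, AlMe3, CH2Cl2, 0 °C → rt; aq. KNa tartrate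
Reagents that add atoms: N,O-dimethylhydroxylamine hydrochloride, CNOC.Cl
Why: Aminolysis of the lactone by the aluminium amide (Weinreb amide formation) opens the ring at the acyl carbon only, so that C3a becomes the amide and C2a the free primary alcohol, which differentiates the two oxygenated carbons.

Step 12
Reactants: 22 γ-hydroxy Weinreb amide
Product: 23 C2a tert-butyldiphenylsilyl ether
Conditions: t-BuPh2SiCl, imidazole, DMF, rt
Reagents that add atoms: tert-butyldiphenylsilyl chloride, CC(C)(C)[Si](Cl)(c1ccccc1)c1ccccc1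
Why: Silylation of the primary alcohol traps the hydroxy amide before it can close back to the lactone and gives a C2a protecting group that tolerates heat, hydride and the later benzylation.

Step 13
Reactants: 23 furan–alkyne silyl ether amide
Product: 25 aryltetralin with free 7-hydroxyl, via oxa-bridged cycloadduct 24 (not isolated)
Conditions: PhCl (0.01 M), BHT (0.1 equiv), 170 °C, sealed tube; then pyridinium p-toluenesulfonate (5 mol %), 60 °C
Reagents that add atoms: none
Why: On heating, the 4-methoxyfuran acts as the diene (C4a, C5, C6, C7) and the terminal alkyne as the 2π partner (C8a, C8) in an intramolecular [4+2] cycloaddition that forms C4a–C8a and C7–C8 and gives the 7-oxanorbornadiene 24; mild acid (or the phenol already formed) then ionises the C4a–O bond to a cation that is tertiary, allylic on both sides and delocalised through C5=C6 onto the methoxy oxygen, and loss of the proton from C7 aromatises ring A with the hydroxyl on C7. The closest known reaction type is the intramolecular Diels–Alder reaction of electron-rich furans with tethered unactivated π-bonds, followed by ring-opening aromatisation of the oxygen-bridged adduct to a phenol. Ring B closes as the six-membered ring spanned by the four-carbon tether C1–C4 when C4a–C8a forms (the tether sits on the diene terminus, so only the fused mode is possible), and ring A closes as the six-membered carbocycle of the cycloadduct itself. No lasting stereocentre is created: the bridgeheads C4a and C7 are transient, both facial adducts converge on the same arene, and C1, C2 and C3 are spectators. The step needs regiocontrol, which the tether (C8a onto C4a) and the methoxy-stabilised C4a cation (hydroxyl on C7 only) secure, and it needs the cycloaddition to outrun decomposition of the furan, which is helped by the donor methoxy group and by the chain, whose lowest-energy rotamer about C2–C3 (the two hydrogens anti) already holds C1 and C4 gauche with all three substituents equatorial in the forming ring. The open-chain amide is used instead of the lactone so that no trans-fused five-membered ring strains the transition state, and the gain in aromaticity should make the sequence irreversible.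

Step 14
Reactants: 25 aryltetralin Weinreb amide
Product: 27 C3a primary alcohol with free 7-hydroxyl, via aldehyde 26 (not isolated)
Conditions: iBu2AlH, THF, −78 °C; aq. KNa tartrate; then NaBH4, MeOH, 0 °C
Reagents that add atoms: none
Why: iBu2AlH reduces the Weinreb amide to the aldehyde through a stable chelated tetrahedral intermediate and NaBH4 then gives the primary alcohol, with the equatorial C3 centre expected to be retained.

Step 15
Reactants: 27 phenol alcohol
Product: 28 tribenzyl ether silyl ether
Conditions: NaH, BnBr, Bu4NI (cat.), DMF, 0 °C → rt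
Reagents that add atoms: benzyl bromide, BrCc1ccccc1
Why: Double Williamson etherification benzylates the phenoxide and the primary alkoxide in one operation, and the bulky tert-butyldiphenylsilyl group is not expected to migrate to the neighbouring alkoxide.

Step 16
Reactants: 28 tribenzyl ether silyl ether
Product: 29 C2a alcohol
Conditions: Bu4NF, THF, rt
Reagents that add atoms: none
Why: Fluoride-induced cleavage of the silyl ether should free C2a–OH as the only hydroxyl group in the molecule.

Step 17
Reactants: 29 C2a alcohol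
Product: 30 tribenzyl C2a hydrogen sulfate
Conditions: SO3·pyridine, pyridine, 40 °C; aq. NaHCO3
Reagents that add atoms: sulfur trioxide–pyridine complex, O=S(=O)([O-])[n+]1ccccc1
Why: O-Sulfation of the single free alcohol with the SO3–pyridine complex should give the sulfate monoester at C2a and nowhere else.

Step 18
Reactants: 30 tribenzyl C2a hydrogen sulfate
Product: 31 target
Conditions: H2 (1 atm), 10 % Pd/C, MeOH, rt
Reagents that add atoms: none
Why: Hydrogenolysis over Pd/C should remove the three benzyl ethers, while alkyl sulfate monoesters and the C1–aryl bond are stable to these neutral reductive conditions.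

**Compound list**

1 | 4-bromofuran-2-carbaldehyde | O=Cc1cc(Br)co1 | starting material
2 | 4-bromo-2-(dimethoxymethyl)furan | COC(OC)c1cc(Br)co1 | intermediate (not isolated)
3 | 2-(dimethoxymethyl)-4-methoxyfuran | COC(OC)c1cc(OC)co1 | intermediate (not isolated)
4 | 4-methoxyfuran-2-carbaldehyde | COc1coc(C=O)c1 | intermediate
5 | 4-(benzyloxy)-3-methoxybenzaldehyde | COc1cc(C=O)ccc1OCc1ccccc1 | starting material
6 | 2,2-dimethyl-1,3-dioxane-4,6-dione (Meldrum's acid) | CC1(C)OC(=O)CC(=O)O1 | starting material
7 | 5-[4-(benzyloxy)-3-methoxybenzylidene]-2,2-dimethyl-1,3-dioxane-4,6-dione | COc1cc(C=C2C(=O)OC(C)(C)OC2=O)ccc1OCc1ccccc1 | intermediate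
8 | ethynyltrimethylsilane | C#C[Si](C)(C)C | starting material
9 | 5-[(1S)-1-[4-(benzyloxy)-3-methoxyphenyl]-3-(trimethylsilyl)prop-2-yn-1-yl]-2,2-dimethyl-1,3-dioxane-4,6-dione | COc1cc([C@@H](C#C[Si](C)(C)C)C2C(=O)OC(C)(C)OC2=O)ccc1OCc1ccccc1 | intermediate
10 | (3S)-3-[4-(benzyloxy)-3-methoxyphenyl]-5-(trimethylsilyl)pent-4-ynoic acid | COc1cc([C@@H](C#C[Si](C)(C)C)CC(=O)O)ccc1OCc1ccccc1 | intermediate
11 | (4S)-4-benzyl-1,3-oxazolidin-2-one | O=C1N[C@@H](Cc2ccccc2)CO1 | starting material
12 | mixed anhydride of acid 10 and pivalic acid | COc1cc([C@@H](C#C[Si](C)(C)C)CC(=O)OC(=O)C(C)(C)C)ccc1OCc1ccccc1 | intermediate (not isolated)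
13 | (4S)-4-benzyl-3-[(3S)-3-[4-(benzyloxy)-3-methoxyphenyl]-5-(trimethylsilyl)pent-4-ynoyl]-1,3-oxazolidin-2-one | COc1cc([C@@H](C#C[Si](C)(C)C)CC(=O)N2[C@@H](Cc3ccccc3)COC2=O)ccc1OCc1ccccc1 | intermediate
14 | tert-butyl bromoacetate | CC(C)(C)OC(=O)CBr | starting material
15 | tert-butyl (3S,4S)-3-[(4S)-4-benzyl-2-oxo-1,3-oxazolidine-3-carbonyl]-4-[4-(benzyloxy)-3-methoxyphenyl]-6-(trimethylsilyl)hex-5-ynoate | COc1cc([C@@H](C#C[Si](C)(C)C)[C@H](CC(=O)OC(C)(C)C)C(=O)N2[C@@H](Cc3ccccc3)COC2=O)ccc1OCc1ccccc1 | intermediate
16 | tert-butyl (3S,4S)-4-[4-(benzyloxy)-3-methoxyphenyl]-3-(hydroxymethyl)-6-(trimethylsilyl)hex-5-ynoate | COc1cc([C@@H](C#C[Si](C)(C)C)[C@H](CC(=O)OC(C)(C)C)CO)ccc1OCc1ccccc1 | intermediate (not isolated)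
17 | (4S)-4-[(1S)-1-[4-(benzyloxy)-3-methoxyphenyl]-3-(trimethylsilyl)prop-2-yn-1-yl]oxolan-2-one | COc1cc([C@@H](C#C[Si](C)(C)C)[C@@H]2CC(=O)OC2)ccc1OCc1ccccc1 | intermediate
18 | 3,4-trans aldol acetate of 17 and 4 (acetoxy(4-methoxyfuran-2-yl)methyl group on the lactone α-carbon, both epimers at the acetoxy carbon) | COc1cc([C@@H](C#C[Si](C)(C)C)[C@@H]2[C@@H](C(OC(C)=O)c3cc(OC)co3)C(=O)OC2)ccc1OCc1ccccc1 | intermediate (not isolated)
19 | (3E,4R)-4-[(1S)-1-[4-(benzyloxy)-3-methoxyphenyl]-3-(trimethylsilyl)prop-2-yn-1-yl]-3-[(4-methoxyfuran-2-yl)methylidene]oxolan-2-one | COc1cc([C@@H](C#C[Si](C)(C)C)[C@@H]2/C(=C\c3cc(OC)co3)C(=O)OC2)ccc1OCc1ccccc1 | intermediate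
20 | (4R)-4-[(1S)-1-[4-(benzyloxy)-3-methoxyphenyl]-3-(trimethylsilyl)prop-2-yn-1-yl]-3-[(4-methoxyfuran-2-yl)methyl]oxolan-2-one, mixture of epimers at the lactone α-carbon (C3) | COc1cc([C@@H](C#C[Si](C)(C)C)[C@@H]2C(Cc3cc(OC)co3)C(=O)OC2)ccc1OCc1ccccc1 | intermediate
21 | (3R,4R)-4-[(1R)-1-[4-(benzyloxy)-3-methoxyphenyl]prop-2-yn-1-yl]-3-[(4-methoxyfuran-2-yl)methyl]oxolan-2-one | COc1cc([C@@H](C#C)[C@@H]2[C@@H](Cc3cc(OC)co3)C(=O)OC2)ccc1OCc1ccccc1 | intermediate
22 | (2R,3R,4R)-4-[4-(benzyloxy)-3-methoxyphenyl]-3-(hydroxymethyl)-N-methoxy-2-[(4-methoxyfuran-2-yl)methyl]-N-methylhex-5-ynamide | COc1cc([C@@H](C#C)[C@@H](CO)[C@@H](Cc2cc(OC)co2)C(=O)N(C)OC)ccc1OCc1ccccc1 | intermediate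
23 | (2R,3R,4R)-4-[4-(benzyloxy)-3-methoxyphenyl]-3-{[tert-butyl(diphenyl)silyl]oxymethyl}-N-methoxy-2-[(4-methoxyfuran-2-yl)methyl]-N-methylhex-5-ynamide (key-step precursor) | COc1cc([C@@H](C#C)[C@@H](CO[Si](c2ccccc2)(c2ccccc2)C(C)(C)C)[C@@H](Cc2cc(OC)co2)C(=O)N(C)OC)ccc1OCc1ccccc1 | intermediate
24 | oxygen-bridged [4+2] adduct: ring B fused at C4a–C8a to a 7-oxabicyclo[2.2.1]hepta-2,5-diene (O between C4a and C7, C5=C6–OMe, C8a=C8); one of the two bridge diastereomers is drawn, both give 25 | COc1cc([C@H]2C3=C[C@@H]4O[C@@]3(C[C@@H](C(=O)N(C)OC)[C@@H]2CO[Si](c3ccccc3)(c3ccccc3)C(C)(C)C)C=C4OC)ccc1OCc1ccccc1 | intermediate (not isolated)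
25 | (2R,3R,4S)-4-[4-(benzyloxy)-3-methoxyphenyl]-3-{[tert-butyl(diphenyl)silyl]oxymethyl}-6-hydroxy-N,7-dimethoxy-N-methyl-1,2,3,4-tetrahydronaphthalene-2-carboxamide (key-step product) | COc1cc([C@H]2c3cc(O)c(OC)cc3C[C@@H](C(=O)N(C)OC)[C@@H]2CO[Si](c3ccccc3)(c3ccccc3)C(C)(C)C)ccc1OCc1ccccc1 | intermediate
26 | (2R,3R,4S)-4-[4-(benzyloxy)-3-methoxyphenyl]-3-{[tert-butyl(diphenyl)silyl]oxymethyl}-6-hydroxy-7-methoxy-1,2,3,4-tetrahydronaphthalene-2-carbaldehyde | COc1cc([C@H]2c3cc(O)c(OC)cc3C[C@@H](C=O)[C@@H]2CO[Si](c3ccccc3)(c3ccccc3)C(C)(C)C)ccc1OCc1ccccc1 | intermediate (not isolated)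
27 | (6R,7R,8S)-8-[4-(benzyloxy)-3-methoxyphenyl]-7-{[tert-butyl(diphenyl)silyl]oxymethyl}-6-(hydroxymethyl)-3-methoxy-5,6,7,8-tetrahydronaphthalen-2-ol | COc1cc([C@H]2c3cc(O)c(OC)cc3C[C@@H](CO)[C@@H]2CO[Si](c3ccccc3)(c3ccccc3)C(C)(C)C)ccc1OCc1ccccc1 | intermediate
28 | (1S,2R,3R)-7-(benzyloxy)-1-[4-(benzyloxy)-3-methoxyphenyl]-3-[(benzyloxy)methyl]-2-{[tert-butyl(diphenyl)silyl]oxymethyl}-6-methoxy-1,2,3,4-tetrahydronaphthalene | COc1cc([C@H]2c3cc(OCc4ccccc4)c(OC)cc3C[C@@H](COCc3ccccc3)[C@@H]2CO[Si](c3ccccc3)(c3ccccc3)C(C)(C)C)ccc1OCc1ccccc1 | intermediate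
29 | [(1S,2R,3R)-7-(benzyloxy)-1-[4-(benzyloxy)-3-methoxyphenyl]-3-[(benzyloxy)methyl]-6-methoxy-1,2,3,4-tetrahydronaphthalen-2-yl]methanol | COc1cc([C@H]2c3cc(OCc4ccccc4)c(OC)cc3C[C@@H](COCc3ccccc3)[C@@H]2CO)ccc1OCc1ccccc1 | intermediate
30 | [(1S,2R,3R)-7-(benzyloxy)-1-[4-(benzyloxy)-3-methoxyphenyl]-3-[(benzyloxy)methyl]-6-methoxy-1,2,3,4-tetrahydronaphthalen-2-yl]methyl hydrogen sulfate | COc1cc([C@H]2c3cc(OCc4ccccc4)c(OC)cc3C[C@@H](COCc3ccccc3)[C@@H]2COS(=O)(=O)O)ccc1OCc1ccccc1 | intermediate
31 | [(1S,2R,3R)-7-hydroxy-1-(4-hydroxy-3-methoxyphenyl)-3-(hydroxymethyl)-6-methoxy-1,2,3,4-tetrahydronaphthalen-2-yl]methyl hydrogen sulfate (CNP0184747.1) | COc1cc([C@H]2c3cc(O)c(OC)cc3C[C@@H](CO)[C@@H]2COS(=O)(=O)O)ccc1O | target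

**Step count**

Total: 18 steps. Longest linear sequence: 17 steps (5 to 31, steps 2–18); step 1 supplies aldehyde 4 for the convergent step 8.

**Steps most likely to fail**

Step 13. The cycloaddition of the unactivated terminal alkyne may be slower than thermal or acid-induced breakdown of the electron-rich furan, so that material is lost before ring B closes. The fallback sets out from 23 and activates the 2π partner with a halogen that is later removed. The alkyne is metalated with LiN(SiMe3)2 in THF at −78 °C and brominated with CBr4 to give the bromoalkyne F1. Its C–Br carbon gains stability on going from sp to sp2, which should lower the barrier and allow a lower temperature in PhCl. The cycloaddition then gives the bromo oxa-bridged adduct F2, and acid-induced bridge opening gives the 8-bromophenol F3 (bromine on C8). Formate reduction of the aryl bromide (Pd(OAc)2, PPh3, HCO2H, Et3N, DMF, 60 °C) leaves the benzyl ether intact and comes back to the route at 25.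

Step 11. Ring opening of the hindered 3,4-disubstituted lactone by the aluminium amide may stall, the γ-hydroxy amide may close back to the lactone during work-up, and the Lewis-acidic aluminium species may attack the furan enol ether. The fallback sets out from 21 and opens the ring by saponification instead. LiOH in THF–water gives the lithium hydroxy carboxylate F4, which is silylated without acidification (t-BuPh2SiCl, imidazole, DMF) to the silyl ether silyl ester F5. Aqueous K2CO3 in methanol cleaves only the silyl ester and gives the silyloxy acid F6. Carbodiimide coupling with MeNH(OMe)·HCl and iPr2NEt then comes back to the route at 23.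

Step 8. The aldol addition of the hindered enolate to the sensitive aldehyde may reverse on warming, and the elimination may be incomplete or give alkene isomers. The fallback sets out from 17 and replaces the aldol–elimination by an olefination. C-Phosphorylation of the lactone enolate (LiN(iPr)2, two equivalents, then ClP(O)(OEt)2, THF, −78 °C → rt) gives the α-phosphono lactone F7. Horner–Wadsworth–Emmons reaction with 4 (NaH, THF, 0 °C) should give the E-alkylidene lactone and comes back to the route at 19.

**Further compounds**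

F1 | step 13 | 6-bromo derivative of 23 (C≡C–Br in place of C≡C–H, configuration as in 23) | COc1cc([C@@H](C#CBr)[C@@H](CO[Si](c2ccccc2)(c2ccccc2)C(C)(C)C)[C@@H](Cc2cc(OC)co2)C(=O)N(C)OC)ccc1OCc1ccccc1
F2 | step 13 | 8-bromo derivative of the oxygen-bridged adduct 24 (one bridge diastereomer drawn) | COc1cc([C@H]2C3=C(Br)[C@@H]4O[C@@]3(C[C@@H](C(=O)N(C)OC)[C@@H]2CO[Si](c3ccccc3)(c3ccccc3)C(C)(C)C)C=C4OC)ccc1OCc1ccccc1
F3 | step 13 | 8-bromo derivative of 25 (tetralin numbering; bromine between C7–OH and C8a) | COc1cc([C@H]2c3c(Br)c(O)c(OC)cc3C[C@@H](C(=O)N(C)OC)[C@@H]2CO[Si](c3ccccc3)(c3ccccc3)C(C)(C)C)ccc1OCc1ccccc1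
F4 | step 11 | lithium (2R,3R,4R)-4-[4-(benzyloxy)-3-methoxyphenyl]-3-(hydroxymethyl)-2-[(4-methoxyfuran-2-yl)methyl]hex-5-ynoate | COc1cc([C@@H](C#C)[C@@H](CO)[C@@H](Cc2cc(OC)co2)C(=O)[O-])ccc1OCc1ccccc1.[Li+]
F5 | step 11 | tert-butyldiphenylsilyl ester of the C2a tert-butyldiphenylsilyl ether of the acid of F4 | COc1cc([C@@H](C#C)[C@@H](CO[Si](c2ccccc2)(c2ccccc2)C(C)(C)C)[C@@H](Cc2cc(OC)co2)C(=O)O[Si](c2ccccc2)(c2ccccc2)C(C)(C)C)ccc1OCc1ccccc1
F6 | step 11 | (2R,3R,4R)-4-[4-(benzyloxy)-3-methoxyphenyl]-3-{[tert-butyl(diphenyl)silyl]oxymethyl}-2-[(4-methoxyfuran-2-yl)methyl]hex-5-ynoic acid | COc1cc([C@@H](C#C)[C@@H](CO[Si](c2ccccc2)(c2ccccc2)C(C)(C)C)[C@@H](Cc2cc(OC)co2)C(=O)O)ccc1OCc1ccccc1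
F7 | step 8 | diethyl phosphonate on the α-carbon of lactone 17 (mixture of epimers at that carbon) | COc1cc([C@@H](C#C[Si](C)(C)C)[C@@H]2C(P(=O)(OCC)OCC)C(=O)OC2)ccc1OCc1ccccc1
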